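## Structural features

The target 15 is a diarylmethane in which a single methylene carbon links C6 of ring A to C1' of ring B. There is no further ring and no stereocentre, so the whole problem is regiochemical. Ring A carries CH2OH at C1, hydroxyls at C3 and C4, bromine at C5 and the bridge at C6, while ring B carries hydroxyls at C3' and C4' and bromines at C5' and C6', so each ring has five contiguous substituents and a single C–H (C2, C2'). The fragile groups are the two catechols (oxidised in air under base), the C1 benzylic alcohol, which is para to the C4 hydroxyl and ionises easily towards a quinone methide, the three aryl bromides (lost under hydrogenolysis or with strongly reducing metals) and the doubly benzylic bridge. The real difficulty is to place bromine next to oxygen and next to the bridge on both rings and still finish under conditions mild enough for four free phenols and the labile benzylic alcohol. The key step exploits the local pattern around C4 and C4', where the phenol carbon of each ring has one ortho neighbour that already bears bromine (C5, C5') and a para carbon that bears carbon (C1, C1'), so that an oxygen delivered from an iodine bound to the phenol oxygen can only reach C3 and C3'. Because both rings show the same pattern, one operation installs both missing oxygens.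

## Logic of the disconnections

15 ⇒ 14. The benzylic O–Si bond is cut last. The C1 hydroxymethyl group is the most labile function of 15, so it stays masked until the end. The forward step must be a hydrolysis in which water is the only nucleophile, so that any ionisation at the benzylic carbon returns to 15, and it must exclude air.

14 ⇒ 12 (through 13). The C3–O and C3'–O bonds are cut. This removes two of the four phenolic oxygens and leaves one oxygen per ring, which simplifies everything earlier: one methyl ether per ring suffices, and the para-directing effect of a single methoxyl can be used twice. The forward step must transfer oxygen to bromine-deactivated phenols without touching the benzylic oxygen or the bridge. For that reason C1 is carried as a silyl ether: a free alcohol would be oxidised, and a formyl group would deactivate the ring A phenol. The quinones 13 must be reduced at once.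

12 ⇒ 10 (through 11). The benzylic O–Si bond is cut. A primary alcohol cannot be silylated selectively beside two acidic ortho-bromophenols, so the forward step silylates all three hydroxyls to 11 and then removes the two aryl silyl groups. The differentiation rests on the much better leaving-group ability of an ortho-bromophenoxide compared with an alkoxide.

10 ⇒ 9. The C1 carbinol is taken back to the aldehyde. The order matters: Lewis-acid ether cleavage would turn a benzylic alcohol or its silyl ether into a benzylic bromide, whereas an aldehyde survives it. The reduction is therefore placed after the demethylation, and needs a neutral work-up because 10 is a para-hydroxybenzyl alcohol.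

9 ⇒ 8. The two O–CH3 bonds are cut. Methyl ethers are the only phenol protection that tolerates the Lewis and Brønsted acids of the carbon–carbon bond-forming steps. The forward cleavage must spare the aldehyde and the aryl bromides.

8 ⇒ 7. The C1–CHO bond is cut. C1 is para to the C4 methoxyl and is the only open para position in the molecule, so an electrophilic formylation should find it. The forward step must prefer C1 over C3 and C3', which are ortho to the methoxyls; ring B is in addition doubly brominated and para-blocked.

7 ⇒ 6. A hydroxyl is added to the bridge carbon so that the bridge can be made by carbonyl addition. The forward deoxygenation is easy because the benzylic cation is stabilised by the para methoxyl of ring B, and the silane hydride does not touch aryl bromides.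

6 ⇒ 5 + 4. The bond between the bridge carbon and C1' is cut. This gives two pieces of similar size, one of them (4) commercial, and the polar addition fixes the position of the bridge on both rings without ambiguity. An acid-mediated benzylation of 2 with an electrophile derived from 4 would make the same bond from 2 directly. However, the ring of that electrophile and ring A of 7 are both more electron-rich than 2, so self-condensation, over-benzylation and ortho attack would compete. The price of the polar route is that 5 must be made and used cold.

5 ⇒ 3 ⇒ 2 ⇒ 1. The C–Mg bond comes from a C–I bond by exchange, which is far faster for iodine than for bromine. The C–I bond comes from iodination of 2 para to its methoxyl, and the O–CH3 bond from methylation of commercial 1. The demand is para rather than ortho iodination of a doubly brominated anisole.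

## Other disconnections considered

Alternative 1: The cut removes both carbon substituents of ring A at once, at C1 and at C6, and treats ring A as an aryne. In the forward sense a fluoride source would release the aryne from 2-bromo-3,4-dimethoxy-6-(trimethylsilyl)phenyl trifluoromethanesulfonate A1. The isocyanide carbon of tert-butyl isocyanide A2 should add at C1, the aryne carbon remote from the C5 bromine. The C6 aryl anion would then add to 2,3-dibromo-4,5-dimethoxybenzaldehyde A3, and the alkoxide would close onto the nitrilium carbon to give the iminoisobenzofuran A4, racemic at its benzylic carbon. Hydrolysis would give the phthalide A5.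
- In its favour: both carbon–carbon bonds to ring A and the complete carbon skeleton arise in one step, and the inductive pull of bromine polarises the aryne in the required sense.
- Against it here: A1 needs a multi-step preparation with bromine beside the silyl triflate unit. The benzylic lactone C–O bond of A5 must be cleaved reductively without loss of three aryl bromides. The final four-fold ether cleavage converts the benzylic alcohol into a bromide that has to be hydrolysed.
- Comparison: the alternative is better than the chosen plan on one structural point, since all four ring oxygens are present from the start and no deactivated phenol has to be oxidised. It is equal in regiochemical certainty at ring A. Like step 3 of the chosen plan, it creates a stereocentre only to remove it. On step economy it should be longer, because both A1 and A3 must be made and four or five operations follow A4.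

Alternative 2: The cut goes through ring A itself, at C2–C3 and C4–C5, so that C3 and C4 with their oxygens come from an alkyne and C5, C6, C1 and C2 from a 2-pyrone. In the forward sense methyl 3-bromo-4-(2,3-dibromo-4,5-dimethoxybenzyl)-2-oxo-2H-pyran-5-carboxylate A6 and di-tert-butoxyethyne A7 would undergo an inverse-electron-demand [4+2] cycloaddition. Decarboxylative retro-[4+2] of the bridged lactone would aromatise it to the benzoate A8.
- In its favour: the electron-poor diene and electron-rich dienophile are well matched, the symmetrical alkyne removes any regiochemical question, ring A is formed fully substituted in one operation, and tert-butyl ethers fall to mild acid.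
- Against it here: A6, a 4-benzylated and 3-brominated coumalate, has no short synthesis. A7 is thermally labile, while a 3,4-disubstituted pyrone may need heat. The ester must be reduced beside three aryl bromides. Ring B still carries methyl ethers, whose Lewis-acid cleavage brings back the benzylic bromide detour.
- Comparison: the alternative is better in placing all six substituents of ring A by construction and in avoiding oxygen transfer to deactivated phenols. On mechanism it is the more predictable key step. On step economy, and in the mildness of the last steps, the chosen plan is ahead.

Alternative 3: The cut removes all three C–Br bonds and leads back to 4-hydroxy-2-(4-hydroxy-3-methoxybenzyl)-5-methoxybenzaldehyde A9, a diarylmethane of two guaiacyl-type rings. In the forward sense three equivalents of electrophilic bromine in acetic acid, the last with an iron promoter, should brominate C5 and C5' ortho to the free hydroxyls and then C6' para to the ring B methoxyl, giving the tribromide A10. Ether cleavage and aldehyde reduction would finish the synthesis without any protecting group.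
- In its favour: the materials are the cheapest, the oxygens are in place, the bromines follow the innate directing effects, and the same stepwise bromination is well established on a single guaiacyl aldehyde ring.
- Against it here: the third bromination must choose C6' over C2' and over C2 of ring A. Ring B is a para-hydroxybenzyl unit open to ipso attack at C1' with cleavage of the bridge. The bridge CH2 can be brominated. A9 itself needs a regioselective benzylation of an aldehyde-deactivated ring.
- Comparison: on step economy this alternative is better than the chosen plan, and its last two operations equal steps 6 and 7 of the chosen route. On mechanism it is less controlled, because the chosen plan brings every bromine in from the starting materials and never brominates an electron-rich diarylmethane.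

Key step: step 9

Remark on the chemistry: 6 carries the only stereocentre that appears in the route; it is formed as the racemate and removed in step 4, so no stereocontrol is required.

## Route

Step 1
Reactants: 1 2,3-dibromophenol
Product: 2 1,2-dibromo-3-methoxybenzene (2,3-dibromoanisole)
Conditions: MeI, K2CO3, acetone, reflux
Reagents that add atoms: iodomethane, CI
Why: Williamson O-methylation of an acidic ortho-bromophenol; the methyl ether is the one phenol mask that should survive the acids of steps 2, 4 and 5.

Step 2
Reactants: 2 1,2-dibromo-3-methoxybenzene
Product: 3 2,3-dibromo-1-iodo-4-methoxybenzene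
Conditions: NIS, TFA (0.3 equiv), MeCN, rt to 50 °C
Reagents that add atoms: N-iodosuccinimide, O=C1CCC(=O)N1I
Why: Electrophilic aromatic iodination; the methoxyl should direct to its para carbon, as in the para halogenation of 3-bromoanisole, and the carbon–iodine bond then marks the future bridge position C1'.

Step 3
Reactants: 3 2,3-dibromo-1-iodo-4-methoxybenzene; 4 2-bromo-3-methoxybenzaldehyde
Product: 6 rac-(2-bromo-3-methoxyphenyl)(2,3-dibromo-4-methoxyphenyl)methanol, via arylmagnesium chloride 5 (not isolated)
Conditions: iPrMgCl·LiCl, THF, −40 °C; then 4, −40 to −10 °C; aq. NH4Cl
Reagents that add atoms: none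
Why: Iodine–magnesium exchange is much faster than bromine–magnesium exchange and is further helped by the ortho bromine, and the ortho-bromoaryl Grignard reagent should be stable at this temperature and add to the aldehyde (Grignard addition); the carbinol is racemic and its stereocentre is removed in step 4.

Step 4
Reactants: 6 rac-(2-bromo-3-methoxyphenyl)(2,3-dibromo-4-methoxyphenyl)methanol
Product: 7 2,3-dibromo-1-(2-bromo-3-methoxybenzyl)-4-methoxybenzene
Conditions: Et3SiH, TFA, CH2Cl2, 0 °C to rt
Reagents that add atoms: none
Why: Ionic hydrogenation; the diarylmethyl cation is stabilised by the para methoxyl of ring B and is trapped by silane hydride, which leaves aryl bromides alone.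

Step 5
Reactants: 7 2,3-dibromo-1-(2-bromo-3-methoxybenzyl)-4-methoxybenzene
Product: 8 3-bromo-2-(2,3-dibromo-4-methoxybenzyl)-4-methoxybenzaldehyde
Conditions: Cl2CHOMe, TiCl4, CH2Cl2, −78 to 0 °C; then H2O
Reagents that add atoms: dichloromethyl methyl ether, COC(Cl)Cl; water, O
Why: Rieche formylation; C1 is para to the ring A methoxyl and ortho to an alkyl group, whereas ring B is doubly brominated and para-blocked, so the formyl group should enter at C1, as is usual for anisoles with a free para position.

Step 6
Reactants: 8 3-bromo-2-(2,3-dibromo-4-methoxybenzyl)-4-methoxybenzaldehyde
Product: 9 3-bromo-2-(2,3-dibromo-4-hydroxybenzyl)-4-hydroxybenzaldehyde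
Conditions: BBr3, CH2Cl2, −78 °C to rt; then ice-water
Reagents that add atoms: none
Why: Lewis-acid cleavage of aryl methyl ethers, done at the aldehyde oxidation level because an aryl aldehyde survives BBr3 while a benzylic alcohol would become a bromide; Bradsher-type cyclisation onto ring B is not expected, since its only open position next to the bridge (C2') is meta to oxygen on a dibrominated ring.

Step 7
Reactants: 9 3-bromo-2-(2,3-dibromo-4-hydroxybenzyl)-4-hydroxybenzaldehyde
Product: 10 2-bromo-3-(2,3-dibromo-4-hydroxybenzyl)-4-(hydroxymethyl)phenol
Conditions: NaBH4, THF–MeOH, 0 °C; aq. NH4Cl
Reagents that add atoms: none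
Why: Borohydride reduction of the aldehyde, as for 4-hydroxybenzaldehyde, with an excess to offset phenoxide formation; aryl bromides are inert and the near-neutral quench protects the para-hydroxybenzyl alcohol.

Step 8
Reactants: 10 2-bromo-3-(2,3-dibromo-4-hydroxybenzyl)-4-(hydroxymethyl)phenol
Product: 12 2-bromo-4-(tert-butyldimethylsilyloxymethyl)-3-(2,3-dibromo-4-hydroxybenzyl)phenol, via tris(silyl ether) 11 (not isolated)
Conditions: TBSCl (3.6 equiv), imidazole, DMF, 0 °C to rt; aq. wash, crude carried on; then K2CO3 (0.5 equiv), MeOH, 0 °C to rt
Reagents that add atoms: tert-butyldimethylsilyl chloride, CC(C)(C)[Si](C)(C)Cl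
Why: Exhaustive silylation followed by selective base-mediated methanolysis of the two aryl silyl ethers; ortho-bromophenoxides are far better leaving groups than an alkoxide, so the primary benzylic silyl ether should remain.

Step 9
Reactants: 12 2-bromo-4-(tert-butyldimethylsilyloxymethyl)-3-(2,3-dibromo-4-hydroxybenzyl)phenol
Product: 14 3-bromo-5-(tert-butyldimethylsilyloxymethyl)-4-(2,3-dibromo-4,5-dihydroxybenzyl)benzene-1,2-diol, via bis-ortho-quinone 13 (not isolated)
Conditions: IBX (2.6 equiv), DMF, rt to 45 °C, dark, Ar; then aq. Na2S2O4, 0 °C
Reagents that add atoms: 2-iodoxybenzoic acid (IBX), O=C1OI(=O)(O)c2ccccc12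
Why: Each phenol oxygen exchanges onto the pentavalent iodine of IBX, and an iodine-bound oxo ligand is then delivered intramolecularly to the adjacent free ring carbon (C3 in ring A, C3' in ring B) while iodine drops to the trivalent state. After tautomerisation the catechol mono-ester of trivalent iodine collapses to the ortho-quinone and 2-iodobenzoic acid, so one equivalent of oxidant per ring forms one C–O bond. Aqueous Na2S2O4 added to the same flask reduces bis-quinone 13 at once to the bis-catechol, before the para-alkyl quinones can tautomerise to quinone methides or add nucleophiles. The closest known reaction type is the regioselective IBX ortho-oxygenation of phenols to ortho-quinones with reductive work-up to catechols, and no ring is closed and no stereocentre is created. Site selectivity is needed and is secured by the substrate, since at each phenol one ortho carbon carries bromine (C5, C5') and the para carbon carries carbon (C1, C1'), which leaves C3 and C3' as the only positions that an oxygen tethered through the phenol oxygen can reach and rules out para-quinone formation. Chemoselectivity rests on the silyl ether, which keeps the primary benzylic oxygen away from an oxidant that would otherwise give the aldehyde, and on the moderate temperature, at which the diarylmethane CH2 should not be attacked. The C1 substituent is kept at the alcohol oxidation level because a para formyl group would deactivate the ring A phenol. Ring B, with two bromines, is the slower ring, hence the modest excess of oxidant and the gentle warming.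

Step 10
Reactants: 14 3-bromo-5-(tert-butyldimethylsilyloxymethyl)-4-(2,3-dibromo-4,5-dihydroxybenzyl)benzene-1,2-diol
Product: 15 3-bromo-4-(2,3-dibromo-4,5-dihydroxybenzyl)-5-(hydroxymethyl)benzene-1,2-diol
Conditions: AcOH–THF–H2O (3:1:1), rt, Ar
Reagents that add atoms: none
Why: Mild acid hydrolysis of a primary silyl ether; water is the only nucleophile present, so any ionisation of the para-hydroxybenzylic carbon should return to 15, and no base is present to promote catechol oxidation.

## Compound list

1 | 2,3-dibromophenol | Oc1cccc(Br)c1Br | starting material
2 | 1,2-dibromo-3-methoxybenzene (2,3-dibromoanisole) | COc1cccc(Br)c1Br | intermediate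
3 | 2,3-dibromo-1-iodo-4-methoxybenzene | COc1ccc(I)c(Br)c1Br | intermediate
4 | 2-bromo-3-methoxybenzaldehyde | COc1cccc(C=O)c1Br | starting material
5 | (2,3-dibromo-4-methoxyphenyl)magnesium chloride, LiCl complex | COc1ccc([Mg]Cl)c(Br)c1Br | intermediate (not isolated)
6 | rac-(2-bromo-3-methoxyphenyl)(2,3-dibromo-4-methoxyphenyl)methanol | COc1cccc(C(O)c2ccc(OC)c(Br)c2Br)c1Br | intermediate
7 | 2,3-dibromo-1-(2-bromo-3-methoxybenzyl)-4-methoxybenzene | COc1cccc(Cc2ccc(OC)c(Br)c2Br)c1Br | intermediate
8 | 3-bromo-2-(2,3-dibromo-4-methoxybenzyl)-4-methoxybenzaldehyde | COc1ccc(C=O)c(Cc2ccc(OC)c(Br)c2Br)c1Br | intermediate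
9 | 3-bromo-2-(2,3-dibromo-4-hydroxybenzyl)-4-hydroxybenzaldehyde | O=Cc1ccc(O)c(Br)c1Cc1ccc(O)c(Br)c1Br | intermediate
10 | 2-bromo-3-(2,3-dibromo-4-hydroxybenzyl)-4-(hydroxymethyl)phenol | OCc1ccc(O)c(Br)c1Cc1ccc(O)c(Br)c1Br | intermediate
11 | tert-butyl({3-bromo-4-[(tert-butyldimethylsilyl)oxy]-2-{2,3-dibromo-4-[(tert-butyldimethylsilyl)oxy]benzyl}benzyl}oxy)dimethylsilane | CC(C)(C)[Si](C)(C)OCc1ccc(O[Si](C)(C)C(C)(C)C)c(Br)c1Cc1ccc(O[Si](C)(C)C(C)(C)C)c(Br)c1Br | intermediate (not isolated)
12 | 2-bromo-4-(tert-butyldimethylsilyloxymethyl)-3-(2,3-dibromo-4-hydroxybenzyl)phenol | CC(C)(C)[Si](C)(C)OCc1ccc(O)c(Br)c1Cc1ccc(O)c(Br)c1Br | intermediate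
13 | 3-bromo-5-(tert-butyldimethylsilyloxymethyl)-4-[(5,6-dibromo-3,4-dioxocyclohexa-1,5-dien-1-yl)methyl]cyclohexa-3,5-diene-1,2-dione | CC(C)(C)[Si](C)(C)OCC1=CC(=O)C(=O)C(Br)=C1CC1=CC(=O)C(=O)C(Br)=C1Br | intermediate (not isolated)
14 | 3-bromo-5-(tert-butyldimethylsilyloxymethyl)-4-(2,3-dibromo-4,5-dihydroxybenzyl)benzene-1,2-diol | CC(C)(C)[Si](C)(C)OCc1cc(O)c(O)c(Br)c1Cc1cc(O)c(O)c(Br)c1Br | intermediate
15 | 3-bromo-4-(2,3-dibromo-4,5-dihydroxybenzyl)-5-(hydroxymethyl)benzene-1,2-diol | OCc1cc(O)c(O)c(Br)c1Cc1cc(O)c(O)c(Br)c1Br | target

## Step count and least certain steps

Total step count: 10. Longest linear sequence: 10 steps (1 to 15); 4 enters unmodified at step 3.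

Step 9 (key step). The most likely failure is incomplete or uneven oxygen transfer. Ring B is a 2,3-dibromophenol, a poor partner for ligand exchange and oxygen delivery, so the oxidation may stop after ring A. Forcing it by heat invites oxidation at the doubly benzylic bridge and tautomerisation of the para-alkyl quinones before the reductant is added. A more electrophilic oxidant of the same pentavalent iodine class would be the first adjustment of conditions. The fallback changes the approach and sets out from 12. Two-fold MgCl2/Et3N/paraformaldehyde ortho-formylation in MeCN at reflux, a reaction that works well on 2-bromophenol, should give 3-bromo-5-(tert-butyldimethylsilyloxymethyl)-4-(2,3-dibromo-5-formyl-4-hydroxybenzyl)-2-hydroxybenzaldehyde F1. Dakin oxidation with H2O2 and NaOH in THF–water under argon should then pass through 3-bromo-5-(tert-butyldimethylsilyloxymethyl)-4-[2,3-dibromo-5-(formyloxy)-4-hydroxybenzyl]-2-hydroxyphenyl formate F2, which is hydrolysed in the same flask. The fallback returns to the route at 14 with the same C3–O and C3'–O bonds formed.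

Step 5. The most likely failure is formylation at a carbon ortho to a methoxyl (C3 or C3'), steered by titanium coordination to the ether oxygen. Stalling is also possible because C1 is flanked by the bulky benzyl group, and there may be partial ether cleavage. The fallback sets out from 7. Iodination with NIS and TFA, which is governed by the para-directing methoxyl alone, should give 2-bromo-3-(2,3-dibromo-4-methoxybenzyl)-4-iodo-1-methoxybenzene F3. Iodine–magnesium exchange with iPrMgCl·LiCl at −20 °C should give [3-bromo-2-(2,3-dibromo-4-methoxybenzyl)-4-methoxyphenyl]magnesium chloride F4, which has no ortho bromine, and a DMF quench then returns the route to 8.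

Step 3. The most likely failure is loss of MgClBr from the ortho-bromoaryl Grignard reagent to an aryne when the exchange or the addition to the hindered aldehyde is slow, or incomplete exchange. Step 2 shares this exposure through its para-versus-ortho iodination. The fallback uses Friedel–Crafts chemistry and sets out from 2 and 4. NaBH4 reduction of 4 should give (2-bromo-3-methoxyphenyl)methanol F5, which would benzylate an excess of 2 para to its methoxyl under AlCl3 in CH2Cl2. It returns to the route at 7 and bypasses 3, 5 and 6. Positional isomers and over-benzylation are its own weakness, which is why it is the reserve and not the main line.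

Step 10. The most likely failure is acid-induced ionisation at the benzylic carbon, assisted by the para hydroxyl, followed by attack of a second catechol ring and oligomerisation, or air oxidation of the catechols during isolation. The fallback sets out from 14. BBr3 in CH2Cl2 from −78 to 0 °C should convert the silyl ether into 3-bromo-5-(bromomethyl)-4-(2,3-dibromo-4,5-dihydroxybenzyl)benzene-1,2-diol F6. Hydrolysis at high dilution in acetone–water at room temperature, where the ionisation is put to use and captured by a large excess of water, returns the route to 15.

## Further compounds

F1 | step 9 | 3-bromo-5-(tert-butyldimethylsilyloxymethyl)-4-(2,3-dibromo-5-formyl-4-hydroxybenzyl)-2-hydroxybenzaldehyde | CC(C)(C)[Si](C)(C)OCc1cc(C=O)c(O)c(Br)c1Cc1cc(C=O)c(O)c(Br)c1Br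
F2 | step 9 | 3-bromo-5-(tert-butyldimethylsilyloxymethyl)-4-[2,3-dibromo-5-(formyloxy)-4-hydroxybenzyl]-2-hydroxyphenyl formate | CC(C)(C)[Si](C)(C)OCc1cc(OC=O)c(O)c(Br)c1Cc1cc(OC=O)c(O)c(Br)c1Br
F3 | step 5 | 2-bromo-3-(2,3-dibromo-4-methoxybenzyl)-4-iodo-1-methoxybenzene | COc1ccc(I)c(Cc2ccc(OC)c(Br)c2Br)c1Br
F4 | step 5 | [3-bromo-2-(2,3-dibromo-4-methoxybenzyl)-4-methoxyphenyl]magnesium chloride | COc1ccc([Mg]Cl)c(Cc2ccc(OC)c(Br)c2Br)c1Br
F5 | step 3 | (2-bromo-3-methoxyphenyl)methanol | COc1cccc(CO)c1Br
F6 | step 10 | 3-bromo-5-(bromomethyl)-4-(2,3-dibromo-4,5-dihydroxybenzyl)benzene-1,2-diol | BrCc1cc(O)c(O)c(Br)c1Cc1cc(O)c(O)c(Br)c1Br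
A1 | alternative 1 | 2-bromo-3,4-dimethoxy-6-(trimethylsilyl)phenyl trifluoromethanesulfonate | COc1cc([Si](C)(C)C)c(OS(=O)(=O)C(F)(F)F)c(Br)c1OC
A2 | alternative 1 | tert-butyl isocyanide | CC(C)(C)[N+]#[C-]
A3 | alternative 1 | 2,3-dibromo-4,5-dimethoxybenzaldehyde | COc1cc(C=O)c(Br)c(Br)c1OC
A4 | alternative 1 | (Z)-4-bromo-N-tert-butyl-3-(2,3-dibromo-4,5-dimethoxyphenyl)-5,6-dimethoxyisobenzofuran-1(3H)-imine, racemic at C3 | CC(C)(C)/N=C1\OC(c2cc(OC)c(OC)c(Br)c2Br)c2c1cc(OC)c(OC)c2Br
A5 | alternative 1 | 4-bromo-3-(2,3-dibromo-4,5-dimethoxyphenyl)-5,6-dimethoxyisobenzofuran-1(3H)-one, racemic at C3 | O=C1OC(c2cc(OC)c(OC)c(Br)c2Br)c2c1cc(OC)c(OC)c2Br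
A6 | alternative 2 | methyl 3-bromo-4-(2,3-dibromo-4,5-dimethoxybenzyl)-2-oxo-2H-pyran-5-carboxylate | COC(=O)C1=COC(=O)C(Br)=C1Cc1cc(OC)c(OC)c(Br)c1Br
A7 | alternative 2 | di-tert-butoxyethyne | CC(C)(C)OC#COC(C)(C)C
A8 | alternative 2 | methyl 3-bromo-4,5-di-tert-butoxy-2-(2,3-dibromo-4,5-dimethoxybenzyl)benzoate | COC(=O)c1cc(OC(C)(C)C)c(OC(C)(C)C)c(Br)c1Cc1cc(OC)c(OC)c(Br)c1Br
A9 | alternative 3 | 4-hydroxy-2-(4-hydroxy-3-methoxybenzyl)-5-methoxybenzaldehyde | O=Cc1cc(OC)c(O)cc1Cc1ccc(O)c(OC)c1
A10 | alternative 3 | 3-bromo-2-(2,3-dibromo-4-hydroxy-5-methoxybenzyl)-4-hydroxy-5-methoxybenzaldehyde | O=Cc1cc(OC)c(O)c(Br)c1Cc1cc(OC)c(O)c(Br)c1Br
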